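## The problem

The target is a germacranolide. In germacrane numbering, a ten-membered carbocycle (C1–C10) is cis-fused at C6/C7 to an α-methylene γ-butyrolactone (C11 α-carbon, C12 carbonyl, C13 methylene); it carries a C3 ketone conjugated to a 4Z double bond, a C8 angelate and a C1/C10 diol. A ten-membered ring is the hardest size to close end to end, so it should grow out of a smaller ring and not be closed from a chain. Of the five stereocentres, C1 (S) and C10 (S) form a trans secondary/tertiary diol on one flank, and C6 (S), C7 (R) and C8 (R) are contiguous on the other with their three hydrogens on one face. Methylene and sp2 carbons separate the two groups, so the diol can steer the other three only through a rigid intermediate. The fragile groups are the α-methylene lactone (Michael acceptor), the angelate (Z to E), the C1 hydroxyl β to the C3 ketone (dehydration, retro-aldol), and any C8 ketone intermediate, which has the C6 oxygen on its β-carbon. The enabling feature is that C3 and C8 are both oxygenated and 1,6 to each other across the ring. An extra C3–C8 bond gives a cyclohexane-1,2-diol (ring order C3–C2–C1–C10–C9–C8) whose carbinol carbons carry C4=C5 as an isopropenyl group and C7=C6 as the double bond of a dihydrofuran that already holds C6, C7, C11, C12 and the lactone oxygen. This 3-oxy-1,5-diene can undergo a [3,3] shift that cuts C3–C8 and makes C5–C6; in the cyclohexane, C1 and C10 are 1,3 to the carbinol carbons and can set them, and the chair transition state relays C8 to C6.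

## Retrosynthesis

**Lactone carbonyl and exocyclic methylene (31 ⇒ 28).** Target 31 is the diol freed from acetonide 30; 30 is the oxidation product of α-methylene lactol 29; 29 comes from lactol 28 by adding C13. The C11=C13 bond is cut at the aldehyde oxidation level, not at the lactone: the open hydroxy aldehyde of a lactol is methylenated through an enamine without strong base, whereas a lactone enolate would destroy the enone, the angelate and the β-oxygenated C3 ketone. Lactol 28 lacks the Michael acceptor and one carbon. Forward, the aldehyde must react beside a ketone and an ester, and an allylic lactol must be oxidised selectively.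

**Enone and ester (28 ⇒ 23 + 24).** Lactol 28 comes from methyl acetal 27, enone 27 from silyl enol ether 26, and 26 from alcohol 23 and angelic acid 24. Carrying C3 as a silyl enol ether lets C8 be reduced and acylated while no other carbonyl group is present, and places the new double bond at C4–C5. A C3 ketone carried from the ring expansion would instead face the C8 ketone across the ring and invite transannular aldol addition. Forward, the esterification must not isomerise the angelate, and the dehydrogenation must give the ring-cis enone.

**C7–H and C8–H (23 ⇒ 21).** Alcohol 23 is the reduction product of ketone 22, and 22 the C-protonation product of the C8 trimethylsilyl enol ether in 21. Both hydrogens are added after the ring is made, because the ring-E geometry of the C7=C8 enol double bond, held by the fused tetrahydrofuran, leaves only its outer face open. Compound 21 has two stereocentres fewer. Forward, one of two silyl enol ethers must be cleaved, and proton and hydride must both come from the periphery.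

**Ring expansion (21 ⇒ 18; forward: C5–C6 forms, C3–C8 breaks).** Reconnecting C3 to C8 and cutting C5–C6 turns the ten-membered bis(enol ether) 21 into cyclohexanol 18. Compared with closing the ring at C7–C8, C2–C3 or C1–C10 from a chain, this makes the medium ring from a six-membered one in a unimolecular pericyclic step and creates C6 by chirality transfer. Either carbinol oxygen could carry the charge. It is placed on C8, because that alkoxide is the direct product of the last C–C bond formation and its enolate can later be unveiled without acid. The C3 oxygen is capped as a silyl ether that cannot migrate and later serves as the enone precursor. The price is an enolate with the C6 oxygen on its β-carbon. Forward, only the trans-dialkenyl chair may react, the alkoxide must not fragment, and the enolate must be silylated on oxygen.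

**C7–C8 bond (18 ⇒ 11 + 15).** Cyclohexanol 18 is divided into ketone 11 and bromide 15, used as its organometallic. This bond is made last so that the acid-sensitive dihydrofuran (it loses methanol to a furan) passes through a single isolated intermediate. The reverse order, with isopropenyl last, would need equatorial attack past an axial oxygen with an open axial face and should give the cis-dialkenyl isomer. In the chosen order the axial face of C8 is closed by the C10 methyl. Forward, a β-oxido vinyl metal must survive long enough to add to a hindered ketone.

**Dihydrofuran fragment (15 ⇒ 12).** Bromide 15 comes from enol ether 13 by bromination and dehydrobromination, and 13 from commercial acetal 12 by loss of one methanol.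

**C3–C4 bond (11 ⇒ 7 + 8).** Ketone 11 is the silyl ether of ketol 10, the oxidation product of diol 9, which is cut into acyloin 7 and isopropenylmagnesium bromide 8. Adding the isopropenyl group to a C3 ketone next to a free equatorial C8 hydroxyl uses chelation to put it trans to that oxygen, and no protecting group is needed. Forward, the secondary alcohol must be oxidised beside the tertiary one.

**C3 and C8 oxygens (7 ⇒ 4).** Acyloin 7 comes from cis-diol 5, the dihydroxylation product of alkene 4. The two carbons are told apart by the locked chair, not by a reagent: one hydroxyl is axial and the other equatorial. Forward, the oxidant must attack anti to the axial methyl, and only the axial alcohol must be oxidised.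

**C1/C10 diol (4 ⇒ 1).** Acetonide 4 protects trans-diol 3, made from epoxide 2 and this from commercial achiral diene 1. One catalytic asymmetric epoxidation of the trisubstituted double bond is the only enantio-determining step. Opening with hydroxide at the secondary carbon keeps the tertiary centre intact. The trans-fused acetonide is preferred to two separate silyl ethers because it fixes the chair with the C10 methyl axial, and every later face selection rests on that.

## Roads not taken

Alternative 1: The cut is C7–C11 and C6–O, so the lactone is annulated last onto a preformed ten-membered 4Z,6Z-diene A1. Forward, Mn(OAc)3 (trivalent manganese) with Cu(OAc)2 oxidises malonic acid to its radical, which adds at C7; the allyl radical is oxidised and the carboxylate closes on C6 to give the cis-fused α-carboxy lactone A2. Decarboxylative methylenation then gives the methylene lactone.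
- Merits: C11–C13 arrive in two operations, shorter than the lactol sequence of the chosen plan, and the cis fusion follows from five-membered ring closure. In this respect the road is better.
- Weak points: A1 already contains the ten-membered ring with its diene and four oxygenated carbons, so the hardest problem is only moved. The radical must choose C7 over C4 and one face with only the C8 hydroxyl to guide it. Hot acetic acid with an oxidant is unkind to the 4-methoxybenzyl ether and free hydroxyls. C3 oxidation and angeloylation still follow.
- Comparison: the chosen plan forms the ring and sets C6 in one step; it has to set a longer lactone endgame against this.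

Alternative 2: The cut is C2–C3 and C3–C4, with carbon monoxide as C3. Forward, Pd2(dba)3 with AsPh3 (zerovalent palladium) under CO adds to the C4–I bond of the open-chain iodide/stannane A3, inserts CO and couples with the C2 stannane, closing the ten-membered 1E,4Z-dienone A4.
- Merits: the road is convergent. C6–C8 and C10 are set in an open chain by reliable acyclic methods. The 4Z geometry is fixed by the vinyl iodide, which is more secure than the late dehydrogenation of the chosen plan. The angelate is already in place.
- Weak points: an organometallic ten-membered closure needs high dilution and competes with CO-free coupling to the nine-membered ring and with oligomers. The product is a 1-ene, so the C1 hydroxyl must be added by conjugate hydration beside C10 with no good control element and with two acceptor positions in the cross-conjugated dienone.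
- Comparison: if the closure works it is probably shorter overall; the chosen plan has C1–OH from its first steps and no macrocyclisation.

Alternative 3: The cut is C7–C8. Forward, photolysis with (Bu3Sn)2 turns the selenoester A5 into the C8 acyl radical, which adds to C7 of the butenolide; loss of the tributyltin radical from C13 leaves the ten-membered C8 ketone A6 with the α-methylene lactone.
- Merits: ring and methylene lactone form in one neutral step with C6 set beforehand; at the lactone end this is more economical than the chosen plan.
- Weak points: a ten-membered acyl radical closure competes with decarbonylation and simple reduction. C7 is set in the radical addition with no element that enforces the cis fusion. The product has the C8 ketone, the acidic C7–H and the lactone oxygen on the β-carbon together, an elimination-prone array. The ketone must then be reduced beside a methylene lactone, and C3 must still be oxidised.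
- Comparison: the chosen plan never has the C8 ketone and the lactone in one molecule and fixes C7 by protonating a face-differentiated enol ether; it pays with more steps after ring formation.

Key step: step 12

Remark on the chemistry: bromide 15 is racemic at its acetal carbon (C12), so 18–29 are carried as mixtures of the two C12 epimers, which converge when C12 becomes the lactone carbonyl in 30. The target is taken as the open 3-keto-1,10-diol as drawn.

Step 1
Reactants: 1 1-methylcyclohexa-1,4-diene
Product: 2 (1S,6R)-1-methyl-7-oxabicyclo[4.1.0]hept-3-ene (C1–C10 epoxide)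
Conditions: D-fructose-derived Shi ketone (30 mol%), KHSO5 (1.0 equiv, as 2KHSO5·KHSO4·K2SO4), K2CO3, Bu4NHSO4, MeCN/CH2(OMe)2/aq. Na2B4O7 buffer, 0 °C
Reagents that add atoms: potassium peroxymonosulfate, [K+].[O-]S(=O)(=O)OO
Why: Shi epoxidation: the chiral dioxirane reacts much faster with the trisubstituted than with the cis-disubstituted double bond, and its spiro transition state should deliver oxygen to the face that gives the (1S,6R) epoxide, the sense known for 1-substituted cyclohexenes; one equivalent of oxidant limits double epoxidation.

Step 2
Reactants: 2 epoxide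
Product: 3 (1S,2S)-1-methylcyclohex-4-ene-1,2-diol
Conditions: NaOH (2 M aq.), 1,4-dioxane, 100 °C
Reagents that add atoms: water, O
Why: Base-mediated epoxide hydrolysis is an SN2 opening at the secondary carbon (C1) with inversion, and the tertiary C10–O bond is not touched, so the trans diol should form without the ionisation that could erode C10 under acid.

Step 3
Reactants: 3 trans-diol
Product: 4 (3aS,7aS)-2,2,3a-trimethyl-3a,4,7,7a-tetrahydro-1,3-benzodioxole (trans-fused acetonide)
Conditions: 2-methoxypropene, PPTS (cat.), CH2Cl2, 0 °C → rt
Reagents that add atoms: 2-methoxypropene, COC(C)=C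
Why: Acid-catalysed ketalisation with an enol ether; the trans-fused dioxolane can form only with both oxygens equatorial, which locks the ring with the C10 methyl axial for all later face-selective steps.

Step 4
Reactants: 4 acetonide alkene
Product: 5 (3aS,5R,6S,7aS)-2,2,3a-trimethylhexahydro-1,3-benzodioxole-5,6-diol (cis-diol, both hydroxyls anti to the C10 methyl)
Conditions: OsO4 (2 mol%), NMO, acetone/H2O, rt
Reagents that add atoms: N-methylmorpholine N-oxide, C[N+]1([O-])CCOCC1; water, O
Why: Upjohn syn-dihydroxylation; OsO4 should approach the C3=C8 double bond from the face opposite the axial homoallylic methyl, which leaves the C3 hydroxyl axial and the C8 hydroxyl equatorial in the locked chair.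

Step 5
Reactants: 5 cis-diol
Product: 7 (3aS,6R,7aS)-6-hydroxy-2,2,7a-trimethylhexahydro-1,3-benzodioxol-5-one (acyloin: C3 ketone; equatorial C8 hydroxyl), via dibutylstannylene acetal 6 (not isolated)
Conditions: Bu2SnO, toluene, reflux (−H2O); then Br2, 4 Å MS, CH2Cl2, 0 °C
Reagents that add atoms: none
Why: Brominolysis of the dibutylstannylene acetal of a ring cis-diol oxidises one hydroxyl only, the axial one whose carbinol hydrogen is equatorial, so the C3 ketone should form while the equatorial C8 hydroxyl is kept.

Step 6
Reactants: 7 acyloin; 8 isopropenylmagnesium bromide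
Product: 9 (3aS,5R,6R,7aS)-2,2,3a-trimethyl-6-(prop-1-en-2-yl)hexahydro-1,3-benzodioxole-5,6-diol (C3 isopropenyl equatorial; C3 hydroxyl axial and cis to the C8 hydroxyl)
Conditions: 8 (3 equiv), THF, −78 → 0 °C; aq. NH4Cl
Reagents that add atoms: none
Why: Grignard addition to the magnesium alkoxide of an α-hydroxy ketone under Cram chelate control: the chelate holds the C8 oxygen in the carbonyl plane and the nucleophile should enter from the side of the axial C8 hydrogen (equatorial attack), placing isopropenyl trans to the C8 oxygen.

Step 7
Reactants: 9 diol
Product: 10 (3aS,6R,7aS)-6-hydroxy-2,2,3a-trimethyl-6-(prop-1-en-2-yl)hexahydro-1,3-benzodioxol-5-one (C8 ketone, tertiary C3 alcohol)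
Conditions: IBX, DMSO, rt
Reagents that add atoms: none
Why: IBX oxidises the secondary hydroxyl of a 1,2-diol to the ketone without glycol cleavage and cannot oxidise the tertiary one.

Step 8
Reactants: 10 ketol
Product: 11 (3aS,6R,7aS)-6-[(tert-butyldimethylsilyl)oxy]-2,2,3a-trimethyl-6-(prop-1-en-2-yl)hexahydro-1,3-benzodioxol-5-one
Conditions: t-BuMe2SiOTf, 2,6-lutidine, CH2Cl2, −78 → 0 °C
Reagents that add atoms: tert-butyldimethylsilyl trifluoromethanesulfonate, CC(C)(C)[Si](C)(C)OS(=O)(=O)C(F)(F)F
Why: Silyl triflate silylation of a hindered tertiary alcohol; this oxygen later becomes the robust C3 silyl enol ether.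

Step 9
Reactants: 12 2,5-dimethoxytetrahydrofuran
Product: 13 2-methoxy-2,3-dihydrofuran
Conditions: Me3SiOTf (1.0 equiv), i-Pr2NEt, CH2Cl2, −20 °C; distillation
Reagents that add atoms: none
Why: Silyl triflate/amine conversion of an acetal into an enol ether: one methoxy group is ionised to the cyclic oxocarbenium ion and the amine removes the adjacent proton; one equivalent at low temperature should stop before the second elimination to furan.

Step 10
Reactants: 13 2-methoxy-2,3-dihydrofuran
Product: 15 4-bromo-2-methoxy-2,3-dihydrofuran, via 2,3-dibromo-5-methoxytetrahydrofuran 14 (not isolated)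
Conditions: Br2, CH2Cl2, −78 °C; then DBU, −78 °C → rt
Reagents that add atoms: bromine, BrBr
Why: Bromine addition to the enol ether followed by base-induced loss of HBr through the α-bromo ether gives the β-bromo enol ether, the standard route to 5-bromo-3,4-dihydro-2H-pyran applied to the five-membered ring.

Step 11
Reactants: 11 silyloxy ketone; 15 bromide
Product: 18 (3aS,5R,6R,7aS)-6-[(tert-butyldimethylsilyl)oxy]-5-(5-methoxy-4,5-dihydrofuran-3-yl)-2,2,3a-trimethyl-6-(prop-1-en-2-yl)hexahydro-1,3-benzodioxol-5-ol (trans-dialkenyl cyclohexanol; 1S,3R,8R,10S in germacrane numbering; C12 epimers), via (5-methoxy-4,5-dihydrofuran-3-yl)lithium 16 (not isolated), via (5-methoxy-4,5-dihydrofuran-3-yl)cerium dichloride 17 (not isolated)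
Conditions: 15, t-BuLi (2 equiv), THF, −78 °C; CeCl3, −78 °C; then 11, −78 → −40 °C; aq. NaHCO3; base-washed silica
Reagents that add atoms: none
Why: Halogen–lithium exchange and transmetalation give a weakly basic organocerium reagent that adds to the hindered, enolisable ketone while the low temperature holds back ring opening of the β-oxido vinyl metal; the axial face of C8 is closed by the syn-axial C10 methyl, so the alkenyl group should enter equatorially, trans to the isopropenyl group.

Step 12
Reactants: 18 trans-dialkenyl cyclohexanol
Product: 21 ten-membered bis(silyl enol ether) (6S; C3 tert-butyldimethylsilyl and C8 trimethylsilyl enol ethers; C3=C4 and C7=C8 both E in the ring; C1/C10 acetonide; 2-methoxytetrahydrofuran O–C12–C11 fused at C6/C7), via potassium alkoxide 19 (not isolated), via potassium enolate 20 (not isolated)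
Conditions: KH (3 equiv), 18-crown-6 (3 equiv), THF, 0 °C → rt; then Me3SiCl/Et3N, −78 °C
Reagents that add atoms: chlorotrimethylsilane, C[Si](C)(C)Cl
Why: KH with 18-crown-6 turns 18 into the free potassium alkoxide 19, a 3-oxido-1,5-diene (C5=C4–C3–C8(O−)–C7=C6), which should undergo a concerted suprafacial [3,3] sigmatropic shift through a chair transition state in which C5–C6 forms while C3–C8 breaks, the charge ending as the C8 enolate 20. The closest known reaction type is the anionic oxy-Cope ring expansion of trans-1,2-dialkenylcyclohexanols to cyclodec-5-enones, which tolerates a cyclic enol ether as one alkene partner. The ten-membered ring is not closed end to end: it arises by a four-atom ring enlargement, the new C5–C6 bond joining the two alkenyl groups as the bond shared by the cyclohexane and the six-centre array is cut. The single new stereocentre, C6, is set by chirality transfer from C8 and C3: with both alkenyl groups equatorial and both oxygens axial, the chair array places the dihydrofuran oxygen pseudo-equatorial and H6 pseudo-axial, so C5 bonds to the face of C6 that gives 6S, and both new ring double bonds are E with respect to the ring. The step needs the trans-dialkenyl chair and no other conformer, and the trans-fused acetonide secures it by locking the cyclohexane with the alkenyl groups equatorial; the anti (diaxial) disposition of O3 and O8 also rules out silyl migration between them before the shift. Because O3 leaves as a tert-butyldimethylsilyl enol ether, no ketone faces the enolate across the ring and transannular aldol addition is excluded, while the in-ring C6–O bond lies near the nodal plane of the enolate, which disfavours β-elimination. Me3SiCl/Et3N then silylates the enolate on oxygen and gives 21 with two silyl enol ethers of different lability.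

Step 13
Reactants: 21 bis(silyl enol ether)
Product: 23 C8 alcohol (6S,7R,8R; H6 H7 H8 on one face; cis-fused 2-methoxytetrahydrofuran; C3 tert-butyldimethylsilyl enol ether; C1/C10 acetonide), via C8 ketone 22 (not isolated)
Conditions: PPTS (0.1 equiv), MeOH/CH2Cl2, −20 °C; then NaBH4, −20 → 0 °C
Reagents that add atoms: none
Why: Acid-catalysed methanolysis should cleave only the trimethylsilyl enol ether, with C-protonation at C7 on the open outer face of the ring-E enol double bond so that H7 ends cis to H6, while methanol as solvent keeps C12 as its methyl acetal. NaBH4 then reduces the only ketone by peripheral, Felkin–Anh-type attack anti to the C7–C6 ring bond, which should give the 8R carbinol. The ketone is not isolated, so its epimerisable, β-oxygenated C7 centre is never handled.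

Step 14
Reactants: 23 C8 alcohol; 24 angelic acid
Product: 26 C8 angelate (otherwise as 23), via angelic 2,4,6-trichlorobenzoic anhydride 25 (not isolated)
Conditions: 24, 2,4,6-Cl3C6H2COCl, Et3N, toluene, rt; then 23, 80 °C
Reagents that add atoms: none
Why: Yamaguchi esterification through the mixed anhydride acylates hindered secondary alcohols, and leaving out a nucleophilic catalyst should keep the Z geometry of the angelate.

Step 15
Reactants: 26 C8 angelate
Product: 27 4Z-en-3-one (C8 angelate, cis-fused 2-methoxytetrahydrofuran, C1/C10 acetonide)
Conditions: Pd(OAc)2 (1.1 equiv), MeCN, rt → 40 °C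
Reagents that add atoms: none
Why: Saegusa–Ito oxidation: silicon-to-palladium exchange gives the C4-bound divalent palladium enolate and syn β-hydride elimination toward C5 gives the ring enone; the 4Z isomer, with C3 and C6 cis across the double bond, is the geometry found in this ring system and is expected directly or after palladium hydride re-addition.

Step 16
Reactants: 27 enone methyl acetal
Product: 28 lactol (C12 hemiacetal; otherwise as 27)
Conditions: AcOH/THF/H2O (3:1:1), rt
Reagents that add atoms: water, O
Why: The 2-methoxytetrahydrofuran, a 2-deoxy furanoside-type acetal, hydrolyses far faster than the isopropylidene ketal of a ten-membered-ring diol, so only C12 should be unmasked.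

Step 17
Reactants: 28 lactol
Product: 29 α-methylene lactol (C11=C13)
Conditions: aq. CH2O, pyrrolidine (20 mol%), EtCO2H (20 mol%), i-PrOH, 45 °C
Reagents that add atoms: formaldehyde, C=O
Why: Amine-catalysed α-methylenation of aldehydes: the lactol equilibrates with its γ-hydroxy aldehyde, whose enamine undergoes Mannich condensation and elimination, and the enal recloses to the lactol; ketone and ester carbonyls do not form enamines under these conditions.

Step 18
Reactants: 29 α-methylene lactol
Product: 30 α-methylene γ-lactone (C1/C10 acetonide of the target)
Conditions: MnO2 (activated, excess), CH2Cl2, rt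
Reagents that add atoms: none
Why: Activated MnO2 oxidises allylic hemiacetals to the lactones under neutral conditions and leaves the enone, angelate and acetonide alone.

Step 19
Reactants: 30 acetonide
Product: 31 target (1S,6S,7R,8R,10S; 4Z; Z-angelate)
Conditions: TFA/H2O (4:1), CH2Cl2, 0 °C
Reagents that add atoms: none
Why: Acid hydrolysis of the isopropylidene ketal frees the C1/C10 diol; the methylene lactone, angelate and enone tolerate brief aqueous acid at low temperature, and no base is used that could dehydrate the new β-hydroxy ketone.

Compound list
1 | 1-methylcyclohexa-1,4-diene | CC1=CCC=CC1 | starting material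
2 | (1S,6R)-1-methyl-7-oxabicyclo[4.1.0]hept-3-ene | C1=CC[C@H]2O[C@@]2(C)C1 | intermediate
3 | (1S,2S)-1-methylcyclohex-4-ene-1,2-diol | C1=CC[C@H](O)[C@@](C)(O)C1 | intermediate
4 | (3aS,7aS)-2,2,3a-trimethyl-3a,4,7,7a-tetrahydro-1,3-benzodioxole | C1=CC[C@@H]2OC(C)(C)O[C@@]2(C)C1 | intermediate
5 | (3aS,5R,6S,7aS)-2,2,3a-trimethylhexahydro-1,3-benzodioxole-5,6-diol | O[C@H]1C[C@@H]2OC(C)(C)O[C@@]2(C)C[C@H]1O | intermediate
6 | dibutylstannylene acetal of 5 | CCCC[Sn]1(CCCC)O[C@H]2C[C@@H]3OC(C)(C)O[C@@]3(C)C[C@H]2O1 | intermediate
7 | (3aS,6R,7aS)-6-hydroxy-2,2,7a-trimethylhexahydro-1,3-benzodioxol-5-one | O=C1C[C@@H]2OC(C)(C)O[C@@]2(C)C[C@H]1O | intermediate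
8 | isopropenylmagnesium bromide | C=C(C)[Mg]Br | starting material
9 | (3aS,5R,6R,7aS)-2,2,3a-trimethyl-6-(prop-1-en-2-yl)hexahydro-1,3-benzodioxole-5,6-diol | C=C(C)[C@]1(O)C[C@@H]2OC(C)(C)O[C@@]2(C)C[C@H]1O | intermediate
10 | (3aS,6R,7aS)-6-hydroxy-2,2,3a-trimethyl-6-(prop-1-en-2-yl)hexahydro-1,3-benzodioxol-5-one | C=C(C)[C@]1(O)C[C@@H]2OC(C)(C)O[C@@]2(C)CC1=O | intermediate
11 | (3aS,6R,7aS)-6-[(tert-butyldimethylsilyl)oxy]-2,2,3a-trimethyl-6-(prop-1-en-2-yl)hexahydro-1,3-benzodioxol-5-one | C=C(C)[C@]1(O[Si](C)(C)C(C)(C)C)C[C@@H]2OC(C)(C)O[C@@]2(C)CC1=O | intermediate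
12 | 2,5-dimethoxytetrahydrofuran | COC1CCC(OC)O1 | starting material
13 | 2-methoxy-2,3-dihydrofuran | COC1CC=CO1 | intermediate
14 | 2,3-dibromo-5-methoxytetrahydrofuran | COC1CC(Br)C(Br)O1 | intermediate
15 | 4-bromo-2-methoxy-2,3-dihydrofuran | COC1CC(Br)=CO1 | intermediate
16 | (5-methoxy-4,5-dihydrofuran-3-yl)lithium | COC1CC([Li])=CO1 | intermediate
17 | (5-methoxy-4,5-dihydrofuran-3-yl)cerium dichloride | COC1CC(=CO1)[Ce](Cl)Cl | intermediate
18 | trans-dialkenyl cyclohexanol: C8 carbinol with equatorial 5-methoxy-4,5-dihydrofuran-3-yl, C3 with equatorial isopropenyl and axial OTBS, C1/C10 trans-fused acetonide (C12 epimers) | C=C(C)[C@]1(O[Si](C)(C)C(C)(C)C)C[C@@H]2OC(C)(C)O[C@@]2(C)C[C@@]1(O)C3=COC(OC)C3 | intermediate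
19 | potassium C8 alkoxide of 18 | C=C(C)[C@]1(O[Si](C)(C)C(C)(C)C)C[C@@H]2OC(C)(C)O[C@@]2(C)C[C@@]1([O-])C3=COC(OC)C3.[K+] | intermediate
20 | ten-membered potassium C8 enolate (6S) with C3 OTBS enol ether | CC(C)(C)[Si](C)(C)O/C1=C(/C)C[C@@H]2OC(OC)C/C2=C([O-])\C[C@]3(C)OC(C)(C)O[C@H]3C1.[K+] | intermediate
21 | ten-membered bis(silyl enol ether) (6S): C3 OTBS and C8 OTMS enol ethers, both ring double bonds E, C1/C10 acetonide, fused 2-methoxytetrahydrofuran | CC(C)(C)[Si](C)(C)O/C1=C(/C)C[C@@H]2OC(OC)C/C2=C(O[Si](C)(C)C)\C[C@]3(C)OC(C)(C)O[C@H]3C1 | intermediate
22 | ten-membered C8 ketone, H6 and H7 cis, C3 OTBS enol ether | CC(C)(C)[Si](C)(C)O/C1=C(/C)C[C@@H]2OC(OC)C[C@@H]2C(=O)C[C@]3(C)OC(C)(C)O[C@H]3C1 | intermediate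
23 | C8 alcohol (6S,7R,8R), C3 OTBS enol ether | CC(C)(C)[Si](C)(C)O/C1=C(/C)C[C@@H]2OC(OC)C[C@@H]2[C@H](O)C[C@]3(C)OC(C)(C)O[C@H]3C1 | intermediate
24 | angelic acid, (Z)-2-methylbut-2-enoic acid | C/C=C(/C)C(=O)O | starting material
25 | angelic 2,4,6-trichlorobenzoic anhydride | C/C=C(/C)C(=O)OC(=O)c1c(Cl)cc(Cl)cc1Cl | intermediate
26 | C8 angelate, C3 OTBS enol ether | CC(C)(C)[Si](C)(C)O/C1=C(/C)C[C@@H]2OC(OC)C[C@@H]2[C@H](OC(=O)/C(C)=C\C)C[C@]3(C)OC(C)(C)O[C@H]3C1 | intermediate
27 | 4Z-en-3-one with C8 angelate, C12 methyl acetal, C1/C10 acetonide | O=C1/C(C)=C\[C@@H]2OC(OC)C[C@@H]2[C@H](OC(=O)/C(C)=C\C)C[C@]3(C)OC(C)(C)O[C@H]3C1 | intermediate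
28 | C12 lactol of 27 | O=C1/C(C)=C\[C@@H]2OC(O)C[C@@H]2[C@H](OC(=O)/C(C)=C\C)C[C@]3(C)OC(C)(C)O[C@H]3C1 | intermediate
29 | α-methylene lactol | O=C1/C(C)=C\[C@@H]2OC(O)C(=C)[C@@H]2[C@H](OC(=O)/C(C)=C\C)C[C@]3(C)OC(C)(C)O[C@H]3C1 | intermediate
30 | α-methylene γ-lactone, C1/C10 acetonide of the target | O=C1/C(C)=C\[C@@H]2OC(=O)C(=C)[C@@H]2[C@H](OC(=O)/C(C)=C\C)C[C@]3(C)OC(C)(C)O[C@H]3C1 | intermediate
31 | CNP0271189.1 (1S,6S,7R,8R,10S; 4Z) | O=C1/C(C)=C\[C@@H]2OC(=O)C(=C)[C@@H]2[C@H](OC(=O)/C(C)=C\C)C[C@](C)(O)[C@@H](O)C1 | target

Total step count: 19. Longest linear sequence: 17 steps (steps 1–8 and 11–19); steps 9 and 10 make the dihydrofuran fragment.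

Least certain steps

Step 12 (key step). The enolate formed by the shift has the ring oxygen on its β-carbon and may expel it, opening the tetrahydrofuran. Silyl transfer from the C3 enol ether to the enolate may scramble the two oxygens. A slow shift would leave time for fragmentation of the alkoxide. The fallback moves the charge to the C3 oxygen and caps C8 as a methyl ether; it sets out from 10 and comes back at 22.
- Ketol 10 is silylated with N-(trimethylsilyl)imidazole to the trimethylsilyl ether F1.
- Addition of 17 gives the C8 carbinol F2, whose alkoxide is methylated in the same flask with MeOTf to the methyl ether F3.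
- Bu4NF gives the C3 alcohol F4.
- KH/18-crown-6 effects the same [3,3] shift from the C3 alkoxide, and t-BuMe2SiCl traps the simple ketone enolate as the ten-membered C3 silyl enol ether/C8 methyl enol ether F5.
- Oxalic acid in wet methanol hydrolyses the methyl enol ether to ketone 22, which is reduced as in step 13.

Step 11. The β-oxido vinyl metal may ring-open by anti elimination of the ring oxygen before it reaches the ketone, and the doubly hindered carbonyl may be enolised instead of attacked. The fallback builds the enol ether after the C–C bond is made; it sets out from 11 and comes back at 18.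
- The lithium enolate (LDA, THF, −78 °C) of 5-methoxydihydrofuran-2(3H)-one F6 adds to 11 in an aldol reaction to give the β-hydroxy lactone F7.
- i-Bu2AlH reduces it to the lactol F8.
- MsCl/Et3N dehydrates the lactol to the enol ether 18.

Step 13. Facial selectivity in the protonation at C7 and in hydride delivery to C8 rests on the ring conformation alone, so hydride may arrive on the wrong face. The fallback sets out from 22 and comes back at 26: if the reduction gives mainly the C8-epimeric alcohol F9, Mitsunobu esterification of F9 with 24 (PPh3, DIAD) installs the angelate with inversion and replaces step 14.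

Step 15. β-Hydride elimination may go toward the C4 methyl or give the 4E geometry, and silicon-to-palladium exchange at the hindered tetrasubstituted enol ether may be slow. The fallback sets out from 26 and comes back at 27: PhSeCl converts the silyl enol ether into the C4 phenylselenyl ketone F10, and H2O2/pyridine effects selenoxide syn-elimination to the enone.

Step 5. Oxidation may occur at the wrong hydroxyl or go on to the diketone. The fallback uses the better-documented alkylation selectivity of the same tin acetal; it sets out from 5 and comes back at 9.
- Stannylene acetal 6 is alkylated at its equatorial oxygen with 4-methoxybenzyl chloride/CsF to the C8 ether F11.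
- Dess–Martin oxidation gives the ketone F12.
- Addition of 8 gives the tertiary alcohol F13.
- DDQ removes the 4-methoxybenzyl group and gives 9.

Further compounds
F1 | step 12 | trimethylsilyl ether of ketol 10 | C=C(C)[C@]1(O[Si](C)(C)C)C[C@@H]2OC(C)(C)O[C@@]2(C)CC1=O
F2 | step 12 | C8 carbinol from F1 and 17 | C=C(C)[C@]1(O[Si](C)(C)C)C[C@@H]2OC(C)(C)O[C@@]2(C)C[C@@]1(O)C3=COC(OC)C3
F3 | step 12 | C8 methyl ether of F2 | C=C(C)[C@]1(O[Si](C)(C)C)C[C@@H]2OC(C)(C)O[C@@]2(C)C[C@@]1(OC)C3=COC(OC)C3
F4 | step 12 | C3 alcohol with C8 methoxy group | C=C(C)[C@]1(O)C[C@@H]2OC(C)(C)O[C@@]2(C)C[C@@]1(OC)C3=COC(OC)C3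
F5 | step 12 | ten-membered C3 OTBS enol ether and C8 methyl enol ether (6S) | CC(C)(C)[Si](C)(C)O/C1=C(/C)C[C@@H]2OC(OC)C/C2=C(OC)\C[C@]3(C)OC(C)(C)O[C@H]3C1
F6 | step 11 | 5-methoxydihydrofuran-2(3H)-one | COC1CCC(=O)O1
F7 | step 11 | β-hydroxy lactone from 11 and F6 | C=C(C)[C@]1(O[Si](C)(C)C(C)(C)C)C[C@@H]2OC(C)(C)O[C@@]2(C)C[C@@]1(O)C3CC(OC)OC3=O
F8 | step 11 | lactol from F7 | C=C(C)[C@]1(O[Si](C)(C)C(C)(C)C)C[C@@H]2OC(C)(C)O[C@@]2(C)C[C@@]1(O)C3CC(OC)OC3O
F9 | step 13 | C8 epimer of alcohol 23 | CC(C)(C)[Si](C)(C)O/C1=C(/C)C[C@@H]2OC(OC)C[C@@H]2[C@@H](O)C[C@]3(C)OC(C)(C)O[C@H]3C1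
F10 | step 15 | C4 phenylselenyl C3 ketone | O=C1C(C)([Se]c2ccccc2)C[C@@H]3OC(OC)C[C@@H]3[C@H](OC(=O)/C(C)=C\C)C[C@]4(C)OC(C)(C)O[C@H]4C1
F11 | step 5 | C8 4-methoxybenzyl ether of diol 5 | O[C@H]1C[C@@H]2OC(C)(C)O[C@@]2(C)C[C@H]1OCc3ccc(OC)cc3
F12 | step 5 | C3 ketone with C8 4-methoxybenzyl ether | O=C1C[C@@H]2OC(C)(C)O[C@@]2(C)C[C@H]1OCc3ccc(OC)cc3
F13 | step 5 | C3 isopropenyl carbinol with C8 4-methoxybenzyl ether | C=C(C)[C@]1(O)C[C@@H]2OC(C)(C)O[C@@]2(C)C[C@H]1OCc3ccc(OC)cc3
A1 | alternative 1 | ten-membered 4Z,6Z-diene | O[C@H]1C[C@](C)(O)[C@@H](O[Si](C)(C)C(C)(C)C)C[C@H](OCc2ccc(OC)cc2)/C(C)=C\C=C/1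
A2 | alternative 1 | cis-fused α-carboxy lactone | OC(=O)C1C(=O)O[C@H]2/C=C(/C)[C@@H](OCc3ccc(OC)cc3)C[C@H](O[Si](C)(C)C(C)(C)C)[C@@](C)(O)C[C@H](O)[C@@H]12
A3 | alternative 2 | open-chain C4 vinyl iodide / C2 vinyl stannane | I/C(C)=C\[C@H](O[Si](CC)(CC)CC)[C@H](C(=C)CO[Si](CC)(CC)CC)[C@H](OC(=O)/C(C)=C\C)C[C@](C)(O)/C=C/[Sn](CCCC)(CCCC)CCCC
A4 | alternative 2 | ten-membered 1E,4Z-dien-3-one with C8 angelate | C=C(CO[Si](CC)(CC)CC)[C@H]1[C@@H](O[Si](CC)(CC)CC)/C=C(/C)C(=O)/C=C/[C@@](C)(O)C[C@H]1OC(=O)/C(C)=C\C
A5 | alternative 3 | C8 phenyl selenoester with stannylmethyl butenolide | O=C1O[C@@H](/C=C(/C)[C@H](O[Si](CC)(CC)CC)C[C@@H]2OC(C)(C)O[C@@]2(C)CC(=O)[Se]c3ccccc3)C=C1C[Sn](CCCC)(CCCC)CCCC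
A6 | alternative 3 | ten-membered C8 ketone with cis α-methylene lactone | C=C1C(=O)O[C@H]2/C=C(/C)[C@H](O[Si](CC)(CC)CC)C[C@@H]3OC(C)(C)O[C@@]3(C)CC(=O)[C@@H]12
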